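The readings come from a simulation for an exercise; noise was put on by code.

- At late times Wednesday's run reads target 7.0% of 10 mM at 25.0 h, which is 0.700 mM; Thursday's run, with 40 mM charged and the same partner, reads 0.840 mM, so target in mM does not follow the charge of solid substrate.

| setting | Wednesday's | Thursday's | Saturday's | flask |
|---|---|---|---|---|
| solid substrate | 10 mM | 40 mM | 20 mM | 20 mM |
| partner | 30 mM | 30 mM | 15 mM | 30.0 mM |
| remark | run made earlier | run made earlier | run made earlier |  |
| time |  |  |  | 30 h |

- Wednesday's (time / h: target / %, starting material / %): 2.00: 0, 4.2; 4.00: 0.7, 5.0; 6.00: 1.1, 5.5; 12.0: 2.6, 5.4; 25.0: 7.0, 5.7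
- Thursday's (time / h: target / %, starting material / %): 2.00: 0.6, 0.2; 6.00: 0.4, 0.2; 12.0: 0.4, 1.7; 15.0: 1.2, 0.7; 25.0: 2.1, 1.0
- Saturday's (time / h: target / %, starting material / %): 2.00: 0.4, 2.7; 6.00: 0.4, 3.4; 12.0: 0, 3.6; 15.0: 0.9, 2.4; 25.0: 1.0, 2.8

(each reading ± 0.5 percentage points)

- given per volume of solution although it is solid: solid substrate
- the numbers in the tables scatter by 0.5 percentage points (one standard deviation)
- at the start none of the solid substrate is in solution
- starting material is what solid substrate becomes in solution
- starting material means what is dissolved; the solid is not counted in it

- the target standing at 30 h, as a percentage of the solid substrate charged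
- concentration of starting material in solution at 30 h, in percent of saturation

- Fastest rung: c(starting material) reads about level in Wednesday's run and in Saturday's run, 0.550 mM in Wednesday's run at 6.00 h and 0.560 mM in Saturday's run at 25.0 h. This reckoning takes that level as read and commits to no figure for saturation.
- Middle rung: at that level, with 30.0 mM partner, this reckoning takes target to grow by a steady amount, the target gain, the mM of target made per hour, read as 0.0280 mM h⁻¹ from Wednesday's run, where the same scatter costs fewer mM than in Thursday's run.
- Slowest rung: up to 30 h the gain takes hardly any of the partner, so this reckoning holds c(partner) near its charge and keeps the gain.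
- This reckoning gives target 4.20% for the flask.
- The forecast gives 4.7% and 96%, holding that “excess solid acts as a reservoir”; its target stands above this reckoning.
- The flask gives 3.91% and 3.29%.

    solid substrate ⇌ starting material, rate k1*(cs1 - [starting material]) while solid is left; crystals form when [starting material] > cs1 (solubility = 17.0 mM, k = 3.10 × 10⁻⁴ min⁻¹)
    intermediate A → side product (k = 0.00200 min⁻¹)
    starting material + partner → target (k = 0.0280 L mol⁻¹ min⁻¹)
    starting material → intermediate B (k = 0.00130 min⁻¹)
    starting material → intermediate A (k = 0.00700 min⁻¹)
    partner + intermediate B ⇌ intermediate C (K = 12.0 L mol⁻¹, k = 0.0200 L mol⁻¹ min⁻¹)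

- The forecast's target stands within tolerance, while its saturation stands 93 percentage points above the flask. Starting material has a half-life of 1.7 h by the making of intermediate A alone, shorter than the 14 h by the step to target alone with the other concentrations as charged and short against 30 h, and at 15.0 h it is made 1.00 times as fast as it is used up, each step taken net, a quasi-steady state.
- Read at 3.0 d, the neighbour flask gets 10.1% from the target gain; computed, it holds 8.85%, with 0.076% of the solid substrate left, solid or dissolved.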